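**Strategy.** The chroman is cut at C3–C4 and O1–C2. C4 is a benzylic CH2 on C4a, ortho to the C8a oxygen of ring A, so the unit C4–C4a–C8a–O1 can be released as an ortho-quinone methide from a 2-(tosylmethyl)phenol, while C2–C3 with ring B comes from an arylacetaldehyde. One aminocatalytic formal [4+2] annulation joins the two halves, closes the pyran ring as a chroman-2-ol and sets C3 (R). The precursors are a phloroglucinol-type benzoate carrying one CH2Ts group ortho to a free phenol, and the MOM-protected, prenylated ring-B acetaldehyde. Lactol reduction, Mitsunobu closure and conversion of the C8 ester into the aldehyde finish the route.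

Key step: step 7

Assumption: the sense of induction is taken from the steric-shielding model of diarylprolinol silyl ether enamines, under which the R catalyst should give 3R (the S catalyst would give the mirror image).

Step 1
Reactants: 1 methyl 2,4,6-trihydroxybenzoate
Product: 2 methyl 2,6-dihydroxy-4-methoxybenzoate
Conditions: Me2SO4 (1.0 equiv), K2CO3 (1.1 equiv), acetone, 0 °C → rt
Reagents that add atoms: dimethyl sulfate, COS(=O)(=O)OC
Why: Williamson O-methylation; the 4-OH, para to the ester and the only hydroxyl not held in a hydrogen bond to it, is the most acidic and nucleophilic, so one equivalent of a hard methylating agent with a weak base should stop at the 4-methyl ether.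

Step 2
Reactants: 2 methyl 2,6-dihydroxy-4-methoxybenzoate
Product: 4 methyl 2,6-dihydroxy-4-methoxy-3-[(4-methylphenyl)sulfonylmethyl]benzoate, via hydroxymethyl benzoate 3 (not isolated)
Conditions: aq HCHO (1.0 equiv), TolSO2Na (1.5 equiv), HCO2H/H2O 1:1, rt
Reagents that add atoms: formaldehyde, C=O; sodium p-toluenesulfinate, Cc1ccc(cc1)S(=O)[O-].[Na+]
Why: Three-component sulfonylmethylation of a phenol (Mannich-type: hydroxymethylation, acid ionisation, S-capture by sulfinate); ring 2 is symmetric with one kind of nucleophilic carbon, so a single regioisomer should form, and one equivalent of formaldehyde with excess sulfinate should hold the reaction at the mono-sulfone.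

Step 3
Reactants: 5 3-methoxyphenol
Product: 6 1-methoxy-3-(methoxymethoxy)benzene
Conditions: NaH, MOMCl, THF, 0 °C → rt
Reagents that add atoms: chloromethyl methyl ether (MOMCl), COCCl
Why: O-alkylation of the sodium phenoxide with MOMCl (Williamson type) installs the acetal that directs both metalations and protects the 2'-oxygen to the end.

Step 4
Reactants: 6 1-methoxy-3-(methoxymethoxy)benzene; 7 prenyl bromide
Product: 9 1-methoxy-3-(methoxymethoxy)-2-(3-methylbut-2-enyl)benzene, via aryllithium 8 (not isolated)
Conditions: n-BuLi, THF, 0 °C → rt; CuBr·SMe2 (10 mol %), then 7, −78 °C → rt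
Reagents that add atoms: none
Why: Directed ortho-metalation at the carbon flanked by OMOM and OMe, where both oxygens cooperate, followed by copper-assisted SN2 allylation of the aryl nucleophile at the primary carbon of prenyl bromide.

Step 5
Reactants: 9 1-methoxy-3-(methoxymethoxy)-2-(3-methylbut-2-enyl)benzene; 10 ethylene oxide
Product: 12 2-[4-methoxy-2-(methoxymethoxy)-3-(3-methylbut-2-enyl)phenyl]ethanol, via aryllithium 11 (not isolated)
Conditions: n-BuLi, TMEDA, THF, −20 → 0 °C; 10 (THF solution), −78 °C → rt; H2O quench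
Reagents that add atoms: none
Why: Second directed ortho-metalation, now at the only free position ortho to OMOM, which binds lithium better than OMe, followed by SN2 opening of the epoxide by the aryllithium to give the 2-arylethanol.

Step 6
Reactants: 12 2-[4-methoxy-2-(methoxymethoxy)-3-(3-methylbut-2-enyl)phenyl]ethanol
Product: 13 [4-methoxy-2-(methoxymethoxy)-3-(3-methylbut-2-enyl)phenyl]acetaldehyde
Conditions: Dess–Martin periodinane, CH2Cl2, 0 °C → rt; used at once
Reagents that add atoms: none
Why: Dess–Martin oxidation should stop at the arylacetaldehyde under near-neutral conditions that leave the MOM acetal and the prenyl alkene untouched.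

Step 7
Reactants: 4 methyl 2,6-dihydroxy-4-methoxy-3-[(4-methylphenyl)sulfonylmethyl]benzoate; 13 [4-methoxy-2-(methoxymethoxy)-3-(3-methylbut-2-enyl)phenyl]acetaldehyde
Product: 16 methyl (3R)-2,7-dihydroxy-5-methoxy-3-[4-methoxy-2-(methoxymethoxy)-3-(3-methylbut-2-enyl)phenyl]chromane-8-carboxylate (lactol; both C2 epimers), via ortho-quinone methide 14 (not isolated), via open-chain aldehyde 15 (not isolated)
Conditions: (R)-2-[diphenyl(trimethylsilyloxy)methyl]pyrrolidine (20 mol %), sat. aq NaHCO3, CH2Cl2, 0 °C → rt; 13 in excess (1.5 equiv)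
Reagents that add atoms: none
Why: Bicarbonate deprotonates the phenol next to the sulfonylmethyl group and p-toluenesulfinate leaves (E1cB) to give ortho-quinone methide 14; the E-enamine formed from 13 and the catalyst adds through its nucleophilic carbon to the exocyclic CH2 (bond C3–C4), ring A rearomatises, and hydrolysis releases aldehyde 15, which the C8a phenol captures (bond O1–C2). The closest known reaction type is the diarylprolinol silyl ether-catalysed formal [4+2] annulation of in situ generated ortho-quinone methides with enolisable aldehydes to chroman-2-ols. The pyran ring closes by 6-exo-trig addition of the phenol oxygen to the carbonyl carbon (hemiacetal formation). C3 is set by the catalyst: the CPh2(OTMS) group blocks one face of the s-trans E-enamine, and with the R catalyst the open face should lead to 3R (the aryl group outranks the new CH2 at C3); C2 forms as both epimers and is removed in step 8. The step needs chemoselectivity for the enamine over the free ring-A carbon of a second molecule and over enolisation of 15, which the excess of 13, the slow release of 14 under a weak base and the storage of the aldehyde as the lactol should secure. Ring closure is unambiguous because the other oxygen ortho to C4a is a methyl ether and the C7 hydroxyl cannot reach C2, and the ester does not condense with the amine.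

Step 8
Reactants: 16 methyl (3R)-2,7-dihydroxy-5-methoxy-3-[4-methoxy-2-(methoxymethoxy)-3-(3-methylbut-2-enyl)phenyl]chromane-8-carboxylate
Product: 17 methyl 2,6-dihydroxy-3-[(2R)-3-hydroxy-2-[4-methoxy-2-(methoxymethoxy)-3-(3-methylbut-2-enyl)phenyl]propyl]-4-methoxybenzoate
Conditions: NaBH4, MeOH/THF, −20 → 0 °C
Reagents that add atoms: none
Why: Borohydride reduction of the lactol through its open hydroxy-aldehyde form, run cold so that hydride delivery outruns enolisation at C3; the hindered, hydrogen-bonded benzoate is not reduced.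

Step 9
Reactants: 17 methyl 2,6-dihydroxy-3-[(2R)-3-hydroxy-2-[4-methoxy-2-(methoxymethoxy)-3-(3-methylbut-2-enyl)phenyl]propyl]-4-methoxybenzoate
Product: 18 methyl (3R)-7-hydroxy-5-methoxy-3-[4-methoxy-2-(methoxymethoxy)-3-(3-methylbut-2-enyl)phenyl]chromane-8-carboxylate
Conditions: PPh3, DIAD, THF (dilute), 0 °C → rt
Reagents that add atoms: none
Why: Intramolecular Mitsunobu etherification (6-exo-tet); only the C8a hydroxyl can reach the activated primary carbinol, the reacting carbon is not stereogenic, and C3 is not touched.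

Step 10
Reactants: 18 methyl (3R)-7-hydroxy-5-methoxy-3-[4-methoxy-2-(methoxymethoxy)-3-(3-methylbut-2-enyl)phenyl]chromane-8-carboxylate
Product: 19 methyl (3R)-5-methoxy-7-(methoxymethoxy)-3-[4-methoxy-2-(methoxymethoxy)-3-(3-methylbut-2-enyl)phenyl]chromane-8-carboxylate
Conditions: NaH, MOMCl, DMF, 0 °C → rt
Reagents that add atoms: chloromethyl methyl ether (MOMCl), COCCl
Why: MOM protection of the one remaining phenol (Williamson type), so that the hydride reduction does not pass through a free ortho-hydroxybenzyl alcohol, which in so electron-rich a ring tends to lose water and be reduced on to a methyl group.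

Step 11
Reactants: 19 methyl (3R)-5-methoxy-7-(methoxymethoxy)-3-[4-methoxy-2-(methoxymethoxy)-3-(3-methylbut-2-enyl)phenyl]chromane-8-carboxylate
Product: 20 [(3R)-5-methoxy-7-(methoxymethoxy)-3-[4-methoxy-2-(methoxymethoxy)-3-(3-methylbut-2-enyl)phenyl]chroman-8-yl]methanol
Conditions: LiAlH4, THF, 0 °C → rt; Fieser work-up; used crude
Reagents that add atoms: none
Why: LiAlH4 reduction of the 2,6-dialkoxybenzoate to the benzylic alcohol; acetals, aryl ethers and the isolated alkene are inert to hydride.

Step 12
Reactants: 20 [(3R)-5-methoxy-7-(methoxymethoxy)-3-[4-methoxy-2-(methoxymethoxy)-3-(3-methylbut-2-enyl)phenyl]chroman-8-yl]methanol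
Product: 21 (3R)-5-methoxy-7-(methoxymethoxy)-3-[4-methoxy-2-(methoxymethoxy)-3-(3-methylbut-2-enyl)phenyl]chromane-8-carbaldehyde
Conditions: MnO2 (activated, excess), CH2Cl2, rt
Reagents that add atoms: none
Why: MnO2 oxidation of an electron-rich benzylic alcohol should stop at the aldehyde and does not attack the prenyl group or the acetals.

Step 13
Reactants: 21 (3R)-5-methoxy-7-(methoxymethoxy)-3-[4-methoxy-2-(methoxymethoxy)-3-(3-methylbut-2-enyl)phenyl]chromane-8-carbaldehyde
Product: 22 (3R)-7-hydroxy-3-[2-hydroxy-4-methoxy-3-(3-methylbut-2-enyl)phenyl]-5-methoxychromane-8-carbaldehyde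
Conditions: 3 M aq HCl, MeOH/THF, rt → 40 °C
Reagents that add atoms: none
Why: Acid-catalysed acetal exchange with methanol removes both MOM groups; dilute acid near room temperature is chosen because cyclisation of the 2'-phenol onto the prenyl alkene needs stronger acid.

**Compound list**

1 | methyl 2,4,6-trihydroxybenzoate | COC(=O)c1c(O)cc(O)cc1O | starting material
2 | methyl 2,6-dihydroxy-4-methoxybenzoate | COC(=O)c1c(O)cc(OC)cc1O | intermediate
3 | methyl 2,6-dihydroxy-3-(hydroxymethyl)-4-methoxybenzoate (formed in the flask, not isolated) | COC(=O)c1c(O)cc(OC)c(CO)c1O | intermediate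
4 | methyl 2,6-dihydroxy-4-methoxy-3-[(4-methylphenyl)sulfonylmethyl]benzoate | COC(=O)c1c(O)cc(OC)c(CS(=O)(=O)c2ccc(C)cc2)c1O | intermediate
5 | 3-methoxyphenol | COc1cccc(O)c1 | starting material
6 | 1-methoxy-3-(methoxymethoxy)benzene | COCOc1cccc(OC)c1 | intermediate
7 | prenyl bromide (1-bromo-3-methylbut-2-ene) | CC(C)=CCBr | starting material
8 | [2-methoxy-6-(methoxymethoxy)phenyl]lithium (formed in the flask, not isolated) | COCOc1cccc(OC)c1[Li] | intermediate
9 | 1-methoxy-3-(methoxymethoxy)-2-(3-methylbut-2-enyl)benzene | COCOc1cccc(OC)c1CC=C(C)C | intermediate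
10 | ethylene oxide (oxirane) | C1CO1 | starting material
11 | [4-methoxy-2-(methoxymethoxy)-3-(3-methylbut-2-enyl)phenyl]lithium (formed in the flask, not isolated) | COCOc1c([Li])ccc(OC)c1CC=C(C)C | intermediate
12 | 2-[4-methoxy-2-(methoxymethoxy)-3-(3-methylbut-2-enyl)phenyl]ethanol | COCOc1c(CCO)ccc(OC)c1CC=C(C)C | intermediate
13 | [4-methoxy-2-(methoxymethoxy)-3-(3-methylbut-2-enyl)phenyl]acetaldehyde | COCOc1c(CC=O)ccc(OC)c1CC=C(C)C | intermediate
14 | methyl 2-hydroxy-4-methoxy-5-methylidene-6-oxocyclohexa-1,3-diene-1-carboxylate (ortho-quinone methide, not isolated) | COC(=O)C1=C(O)C=C(OC)C(=C)C1=O | intermediate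
15 | methyl 2,6-dihydroxy-4-methoxy-3-[(2R)-2-[4-methoxy-2-(methoxymethoxy)-3-(3-methylbut-2-enyl)phenyl]-3-oxopropyl]benzoate (not isolated) | COCOc1c([C@H](C=O)Cc2c(O)c(C(=O)OC)c(O)cc2OC)ccc(OC)c1CC=C(C)C | intermediate
16 | methyl (3R)-2,7-dihydroxy-5-methoxy-3-[4-methoxy-2-(methoxymethoxy)-3-(3-methylbut-2-enyl)phenyl]chromane-8-carboxylate (lactol, both C2 epimers) | COCOc1c([C@@H]2C(O)Oc3c(C(=O)OC)c(O)cc(OC)c3C2)ccc(OC)c1CC=C(C)C | intermediate
17 | methyl 2,6-dihydroxy-3-[(2R)-3-hydroxy-2-[4-methoxy-2-(methoxymethoxy)-3-(3-methylbut-2-enyl)phenyl]propyl]-4-methoxybenzoate | COCOc1c([C@H](CO)Cc2c(O)c(C(=O)OC)c(O)cc2OC)ccc(OC)c1CC=C(C)C | intermediate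
18 | methyl (3R)-7-hydroxy-5-methoxy-3-[4-methoxy-2-(methoxymethoxy)-3-(3-methylbut-2-enyl)phenyl]chromane-8-carboxylate | COCOc1c([C@@H]2COc3c(C(=O)OC)c(O)cc(OC)c3C2)ccc(OC)c1CC=C(C)C | intermediate
19 | methyl (3R)-5-methoxy-7-(methoxymethoxy)-3-[4-methoxy-2-(methoxymethoxy)-3-(3-methylbut-2-enyl)phenyl]chromane-8-carboxylate | COCOc1c([C@@H]2COc3c(C(=O)OC)c(OCOC)cc(OC)c3C2)ccc(OC)c1CC=C(C)C | intermediate
20 | [(3R)-5-methoxy-7-(methoxymethoxy)-3-[4-methoxy-2-(methoxymethoxy)-3-(3-methylbut-2-enyl)phenyl]chroman-8-yl]methanol | COCOc1c([C@@H]2COc3c(CO)c(OCOC)cc(OC)c3C2)ccc(OC)c1CC=C(C)C | intermediate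
21 | (3R)-5-methoxy-7-(methoxymethoxy)-3-[4-methoxy-2-(methoxymethoxy)-3-(3-methylbut-2-enyl)phenyl]chromane-8-carbaldehyde | COCOc1c([C@@H]2COc3c(C=O)c(OCOC)cc(OC)c3C2)ccc(OC)c1CC=C(C)C | intermediate
22 | (3R)-7-hydroxy-3-[2-hydroxy-4-methoxy-3-(3-methylbut-2-enyl)phenyl]-5-methoxychromane-8-carbaldehyde | COc1ccc([C@@H]2COc3c(C=O)c(O)cc(OC)c3C2)c(O)c1CC=C(C)C | target

**Step count.** Total: 13 steps. Longest linear sequence: 11 steps (steps 3–13, from 3-methoxyphenol 5).

**Steps most likely to fail**

Step 7. The quinone methide may be consumed by C-alkylation of a second ring-A molecule before the enamine intercepts it, or the C3 configuration may erode through opening of the lactol and enolisation, so that facial control is lost. The fallback is an auxiliary-controlled alkylation that sets out from 13 and 2 and returns at 17. Aldehyde 13 would be oxidised (NaClO2, NaH2PO4, 2-methyl-2-butene) to [4-methoxy-2-(methoxymethoxy)-3-(3-methylbut-2-enyl)phenyl]acetic acid F1, which, through its pivaloyl mixed anhydride and lithiated (R)-4-benzyl-oxazolidin-2-one, would give the imide (4R)-4-benzyl-3-{[4-methoxy-2-(methoxymethoxy)-3-(3-methylbut-2-enyl)phenyl]acetyl}oxazolidin-2-one F2. In parallel, 2 would be bis-allylated (allyl bromide, K2CO3, DMF) to methyl 2,6-bis(allyloxy)-4-methoxybenzoate F3, formylated (POCl3, DMF) to methyl 2,6-bis(allyloxy)-3-formyl-4-methoxybenzoate F4, reduced (NaBH4) to methyl 2,6-bis(allyloxy)-3-(hydroxymethyl)-4-methoxybenzoate F5 and converted (PBr3, Et2O, 0 °C, used freshly) into methyl 2,6-bis(allyloxy)-3-(bromomethyl)-4-methoxybenzoate F6. Deprotonation of F2 (NaHMDS, THF, −78 °C) and alkylation with F6 on the enolate face away from the benzyl group should give methyl 2,6-bis(allyloxy)-3-[(2R)-3-[(4R)-4-benzyl-2-oxo-oxazolidin-3-yl]-2-[4-methoxy-2-(methoxymethoxy)-3-(3-methylbut-2-enyl)phenyl]-3-oxopropyl]-4-methoxybenzoate F7. LiBH4 (THF/MeOH, 0 °C) would remove the auxiliary to give methyl 2,6-bis(allyloxy)-3-[(2R)-3-hydroxy-2-[4-methoxy-2-(methoxymethoxy)-3-(3-methylbut-2-enyl)phenyl]propyl]-4-methoxybenzoate F8, and Pd(PPh3)4 with morpholine would remove both allyl groups to give 17.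

Step 5. The aryllithium may be captured incompletely by the epoxide, through proton transfer or oligomerisation of the epoxide, so that little arylethanol forms. The fallback installs the two carbons one at a time; it sets out from 9 and returns at 12. The same metalation of 9 would be quenched with DMF, a trap that is efficient for hindered aryllithiums, to give 4-methoxy-2-(methoxymethoxy)-3-(3-methylbut-2-enyl)benzaldehyde F9. Wittig methylenation (Ph3P=CH2, THF) would give 1-ethenyl-4-methoxy-2-(methoxymethoxy)-3-(3-methylbut-2-enyl)benzene F10. Hydroboration with 9-BBN, which takes the terminal vinyl group in preference to the trisubstituted prenyl alkene, followed by NaOH/H2O2, should give 12.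

Step 2. Over-reaction is the danger: a second sulfonylmethylation at the remaining ring carbon, or capture of the benzylic cation by a second arene to give a methylene-bridged dimer. The fallback separates the C–C bond formation from the introduction of sulfur; it sets out from 2 and returns at 4. A Mannich reaction (Me2NH, aq HCHO, EtOH, rt) should give methyl 3-[(dimethylamino)methyl]-2,6-dihydroxy-4-methoxybenzoate F11, which as its internal salt resists a second substitution. Heating F11 with sodium p-toluenesulfinate in acetic acid would exchange the amine for the sulfinate by elimination–addition to give 4.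

**Further compounds**

F1 | step 7 | [4-methoxy-2-(methoxymethoxy)-3-(3-methylbut-2-enyl)phenyl]acetic acid | COCOc1c(CC(=O)O)ccc(OC)c1CC=C(C)C
F2 | step 7 | (4R)-4-benzyl-3-{[4-methoxy-2-(methoxymethoxy)-3-(3-methylbut-2-enyl)phenyl]acetyl}oxazolidin-2-one | COCOc1c(CC(=O)N2[C@H](Cc3ccccc3)COC2=O)ccc(OC)c1CC=C(C)C
F3 | step 7 | methyl 2,6-bis(allyloxy)-4-methoxybenzoate | COC(=O)c1c(OCC=C)cc(OC)cc1OCC=C
F4 | step 7 | methyl 2,6-bis(allyloxy)-3-formyl-4-methoxybenzoate | COC(=O)c1c(OCC=C)cc(OC)c(C=O)c1OCC=C
F5 | step 7 | methyl 2,6-bis(allyloxy)-3-(hydroxymethyl)-4-methoxybenzoate | COC(=O)c1c(OCC=C)cc(OC)c(CO)c1OCC=C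
F6 | step 7 | methyl 2,6-bis(allyloxy)-3-(bromomethyl)-4-methoxybenzoate | COC(=O)c1c(OCC=C)cc(OC)c(CBr)c1OCC=C
F7 | step 7 | methyl 2,6-bis(allyloxy)-3-[(2R)-3-[(4R)-4-benzyl-2-oxo-oxazolidin-3-yl]-2-[4-methoxy-2-(methoxymethoxy)-3-(3-methylbut-2-enyl)phenyl]-3-oxopropyl]-4-methoxybenzoate | COCOc1c([C@H](C(=O)N2[C@H](Cc3ccccc3)COC2=O)Cc4c(OCC=C)c(C(=O)OC)c(OCC=C)cc4OC)ccc(OC)c1CC=C(C)C
F8 | step 7 | methyl 2,6-bis(allyloxy)-3-[(2R)-3-hydroxy-2-[4-methoxy-2-(methoxymethoxy)-3-(3-methylbut-2-enyl)phenyl]propyl]-4-methoxybenzoate | COCOc1c([C@H](CO)Cc2c(OCC=C)c(C(=O)OC)c(OCC=C)cc2OC)ccc(OC)c1CC=C(C)C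
F9 | step 5 | 4-methoxy-2-(methoxymethoxy)-3-(3-methylbut-2-enyl)benzaldehyde | COCOc1c(C=O)ccc(OC)c1CC=C(C)C
F10 | step 5 | 1-ethenyl-4-methoxy-2-(methoxymethoxy)-3-(3-methylbut-2-enyl)benzene | COCOc1c(C=C)ccc(OC)c1CC=C(C)C
F11 | step 2 | methyl 3-[(dimethylamino)methyl]-2,6-dihydroxy-4-methoxybenzoate | COC(=O)c1c(O)cc(OC)c(CN(C)C)c1O
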